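- The easy step came first. I took one partner per substrate molecule consumed, so the readings gave the straight mean [partner] over 25.0 min: 0.122 M in amber and 0.295 M in violet, near 0.7 of the charge in each.

common to all: left-handed substrate 0.30 M; right-handed substrate 0.30 M; free catalyst 6.6 mM; impurity 3.5 mM
- amber: partner 0.17 M; run made earlier
- violet: partner 0.40 M; run made earlier
- gamma: partner 0.330 M; time 50 min
- beta: partner 0.150 M; time 50 min

| run | time / min | right-handed substrate / % | left-handed substrate / % |
|---|---|---|---|
| amber | 5.00 | 47.2 | 46.6 |
| amber | 10.0 | 47.0 | 43.9 |
| amber | 15.0 | 45.4 | 42.0 |
| amber | 20.0 | 46.4 | 39.9 |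
| amber | 25.0 | 44.5 | 39.6 |
| violet | 2.00 | 47.7 | 45.4 |
| violet | 6.00 | 44.9 | 39.5 |
| violet | 12.0 | 42.1 | 35.1 |
| violet | 20.0 | 38.6 | 29.9 |
| violet | 25.0 | 37.4 | 27.6 |

(standard deviation of a reading: 0.5 percentage points)

- free catalyst is single-handed; left-handed substrate and right-handed substrate are mirror images of each other, charged as a racemate, each of them at the stated concentration
- an excess is the difference of the two amounts in percent of their sum
- an excess is below zero if the other one leads

1. the winner by excess of right-handed substrate over left-handed substrate among what is left of the two; "neither" if no more than 2 percentage points parts them (gamma / beta / neither)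
2. excess of right-handed substrate over left-handed substrate among what is left of the two at the end, gamma
3. excess of right-handed substrate over left-handed substrate among what is left of the two at the end, beta

- You guessed that gamma would pull ahead of beta on its larger partner charge, so I put a number on that.
- I defined the partner exposure constant, the logarithmic fall of the left-handed substrate divided by mean [partner] and time. Amber read 0.0763 L mol⁻¹ min⁻¹ and violet 0.0806 L mol⁻¹ min⁻¹, so I carried their mean, 0.0784 L mol⁻¹ min⁻¹, for flasks with this catalyst and impurity charge.
- Violet's last reading gave a selectivity factor of 2.05, so I took the logarithmic fall of the right-handed substrate as the left-handed one divided by that factor.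
- I started each flask at 0.7 of its charge, reckoned the substrate lost, and put that back in. Gamma's first round reckoned 0.286 M of substrate lost, which put its mean [partner] at 0.187 M, and the second round gave an excess of 18.5%.
- Beta's first round asked for 0.156 M, more than the 0.150 M charged, so I took partner as the limiting reagent there. Its second round, at 0.0720 M, gave 7.21%.
- The forecast, “roughly first order in partner”, named gamma, with 18.5% for gamma and 8% for beta.
- The flasks gave gamma as the winner, with 17.9% for gamma and 7.60% for beta.

    partner + free catalyst + left-handed substrate → free catalyst + left-handed product (k = 39.0 L² mol⁻² min⁻¹)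
    partner + free catalyst + right-handed substrate → free catalyst + right-handed product (k = 19.0 L² mol⁻² min⁻¹)
    partner → decomposed reagent (k = 0.00260 min⁻¹)
    free catalyst ⇌ dormant form (K = 0.410, k = 0.0670 min⁻¹)
    free catalyst + impurity → spent catalyst (k = 1600 L mol⁻¹ min⁻¹)

- In gamma, the impurity took free catalyst with a half-life of 0.12 min, far shorter than the 18 min half-life of partner through the right-handed step alone at charged concentrations. Free catalyst stood at 33.4% at 25.0 min and 33.3% at 50.0 min, a steady level over which 0.0784 L mol⁻¹ min⁻¹ served gamma.
- A neighbour of gamma was charged with 0.56 M of partner, all else held. The same two rounds gave a mean [partner] of 0.363 M and an excess of 34.9%; the computed flask gave 32.3%.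

(The runs were generated by integration with made-up constants.)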